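## Structural features

The target is a bicyclo[3.2.1]octane in which a chair cyclohexanone (C1–C9–C5–C6–C7–C8) and a cyclopentane (C1–C2–C3–C5–C9) share the bridge C1–C9–C5; C2 and C9 are ketones and C3 is a tertiary carbinol. C1 carries an isobutyryl group and is bonded to the gem-dimethyl carbon C8, so C1–C8 joins two quaternary carbons. C5 and C7 each carry a prenyl group (equatorial at C7), and C3 carries the (Z)-4-hydroxy-4-methylpent-2-enoyl chain. There are four stereocentres, (1R,3S,5S,7R) in this numbering: the bridgeheads C1 and C5 can only be cis, C7 is next to C8, and C3 is next to C5 with its hydroxyl endo (towards C7) and its acyl group exo (towards C9). The C3 hydroxyl is an aldol (β to C9) and an α-ketol (next to C2), so its alkoxide can fragment or undergo acyl shift; the non-enolisable tricarbonyl array at C1 is open to retro-Claisen attack, the Z-γ-hydroxy-enone can isomerise or close to a lactol, and the two trisubstituted alkenes rule out electrophilic oxidants and strong acid. The real difficulty is the congested C1/C8/C5 region, with the absolute configuration of the whole bicycle resting on C1 alone. The key step uses two features: C5 lies between the C9 and C3 carbonyls of a cyclopentane-1,2,4-trione and supports a planar radical, and the C1–C8 bond is the retron of an O-prenyl Claisen shift that leaves C6=C7 as a vinyl group, so 6-endo attack of C5 on C6 closes ring C5–C6–C7–C8–C1–C9 and leaves C7 functionalised.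

## Logic of the disconnections

22 to 21: one C–CH3 bond of the dimethylcarbinol is cut. What remains is a Z-enedione held as a cyclic hemiketal, which is an oxidised furan. The forward step needs a methyl nucleophile that picks the one unhindered ketone among five carbonyls without fragmenting the C3 alkoxide.

21 to 18: no skeletal bond is cut; the two side-chain carbonyls are traced back to the 2,5-disubstituted furan of 18. The Z geometry then comes from the ring and the side chain becomes base-stable. The oxidant must open the furan and leave both prenyl groups alone.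

18 to 15 and 16: the C3–C(furyl) bond is cut. The carbinol becomes a ketone and the bicycle a plain 2,3,9-trione. The forward addition must choose C3 over C2 and the exo face over the endo face.

15 to 13 and 14: the trisubstituted double bond of the C7 prenyl group is cut. A prenyl group cannot be delivered to a carbon radical with the right regiochemistry, an allyl group can. The metathesis catalyst must tolerate the vicinal dione and leave the C5 prenyl group unchanged.

13 to 11 and 12: the C7–CH2 bond is cut. The C7 radical is exactly what the ring closure leaves behind, stored as an iodide. The forward allylation must come from the equatorial side.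

11 to 10: the C5–C6 ring bond and the C7–I bond are cut. The bicycle falls to a monocyclic trione and the C5 and C7 stereocentres disappear. The forward radical closure must be 6-endo and must sustain an iodine-transfer chain.

10 to 9: the C5–I bond is cut. The forward iodination must occur at carbon and not at a prenyl double bond.

9 to 8: the C1–C8 bond is cut in the sense of a [3,3] shift. The bond between two quaternary carbons becomes an O–CH2 bond and the C1 stereocentre becomes a prochiral enol ether. The forward step needs enantioface control and a concerted rather than ionised pathway.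

8 to 6 and 7: the O–CH2 bond is cut. The forward alkylation must go to oxygen, and to the oxygen on C2.

6 to 3 and 4: the C1–C2 and C3–C5 bonds are cut. The ring becomes an acyclic 1,3-diketone and a two-carbon diester. Ring closure must go through the methylene and not the isopropyl methine.

3 to 1 and 2: the bond between the central CH2 and the isobutyryl carbonyl is cut. Acylation must occur at the methyl terminus of the ketone.

## Other disconnections considered

Alternative 1: The cut removes the C2–C3 ring bond and the bond between the side-chain carbonyl and its alkyne carbon, leading back to the bicyclo[3.3.1]nonane-2,3,4,9-tetraone A1 and the lithium acetylide A2.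
- **Forward step.** A2 adds to the central carbonyl of the three-carbonyl bridge of A1. The alkoxide then undergoes an acyloin shift: the ring bond from C2 moves to the neighbouring carbonyl carbon, the attacked carbon leaves the ring as the ynone carbonyl, and the ring contracts to give A3.
- **In favour.** The side chain, the tertiary carbinol and the ring size arrive in one operation. The carbinol configuration follows from the tethered geometry of the shift rather than from the facial choice of an external nucleophile; on this point it is better than the chosen plan. Only semi-hydrogenation and desilylation remain, which is also better than the chosen three-step end game.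
- **Against.** A1 already contains both prenyl groups, the C1/C8 quaternary pair and an oxidised three-carbon bridge, so reaching it should take more steps than the six that lead to 11. Either flanking acyl carbon can migrate, and only one shift puts the carbinol next to C5. A basic acetylide meets a non-enolisable polyketone that is open to retro-Claisen cleavage.
- **Comparison.** The chosen plan builds the smaller bicycle directly by a radical closure, while this route builds a larger one and contracts it by an ionic shift. Overall step economy should favour the chosen plan; end-game economy favours Alternative 1.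

Alternative 2: The cut removes C5–C6 and C1–C8 together, leading back to 6 and the bromo enal A4.
- **Forward step.** Under a chiral quaternary ammonium catalyst the dianion of 6 is alkylated at C5 by A4, and the triacyl carbon C1 then adds to the β,β-dimethyl terminus to close the six-membered ring, giving the aldehyde A5.
- **In favour.** Two bonds, one ring and three stereocentres form in one step, so the bicycle is reached in three steps from commercial materials; this is clearly better than the six of the chosen plan. No Claisen shift and no iodide are needed, and the aldehyde can settle equatorial by enolisation.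
- **Against.** The Michael step must join a fully substituted, strongly stabilised carbanion to a fully substituted alkene carbon, which is congested and reversible. Enantioselection has to come from ion pairing during alkylation of a flat, delocalised dianion, with O-alkylation and C1-alkylation competing. The aldehyde is one carbon short of a prenyl group, so homologation and olefination are needed in the presence of the vicinal dione, three steps against two.
- **Comparison.** The same two bonds are formed as in the chosen plan, but by two-electron chemistry. The chosen plan gives the quaternary–quaternary bond to a sigmatropic shift and the less hindered C5–C6 bond to the radical, which matches each bond to a mechanism suited to it. Both routes are equal in leaving the 2,3-dione for the same end game.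

Alternative 3: The cut removes the C3–C5 ring bond in the sense of a ring contraction, leading back to the 3-diazo-bicyclo[3.3.1]nonane-2,4,9-trione A6.
- **Forward step.** Photolysis of A6 expels nitrogen, bridgehead C5 shifts from the C4 carbonyl to C3, and the ketene is trapped by the alcohol solvent as the exo methyl ester A7.
- **In favour.** Wolff contraction of cyclic 2-diazo-1,3-diketones is among the most dependable ring contractions, and the diazo group is introduced trivially. In mechanistic reliability of its key step it is better than the chosen plan, which needs an untested catalytic Claisen shift and a radical chain.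
- **Against.** The complete bicyclo[3.3.1] core must be made first, and either bridgehead could migrate. A7 has C3–H and an ester, so C3 hydroxylation and conversion of the ester into the Z-hydroxy-enone remain, at least four further steps. Oxidation of the C3 enolate would be expected from the open exo face, which would put the hydroxyl exo, the opposite of the target.
- **Comparison.** The chosen plan sets C3 by exo attack of a carbon nucleophile, which gives the natural configuration directly, and it should be shorter. Both routes are equal in carrying C1, C5 and C7 unchanged through the end game.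

Key step: step 6

Remark on numbering: C1–C9 are used throughout (no C4): C1 and C5 are the bridgeheads, C2–C3 the two-carbon bridge, C6–C7–C8 the three-carbon bridge and C9 the one-carbon bridge; monocyclic precursors carry the same labels, and bicyclic names use these locants.

Assumption: in step 4 the (S,S)-ligand is taken to deliver the dimethylallyl terminus to the Si face of C1; if the sense of induction is the opposite, the (R,R)-ligand is used with no other change.

Remark on tautomers: 6, 8 and 9 are written as single tautomers (6 and 9 are largely enolised); C5 is left undefined in 8, 9 and 10 because it becomes planar in step 6.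

## Route

Step 1
Reactants: 1 6-methylhept-5-en-2-one; 2 ethyl 2-methylpropanoate (ethyl isobutyrate)
Product: 3 2,9-dimethyldec-8-ene-3,5-dione
Conditions: NaH (2.2 equiv), 2 (2 equiv), THF, reflux, slow addition of 1; aq. HCl
Reagents that add atoms: none
Why: Crossed Claisen condensation; the methyl ketone is acylated at its CH3 terminus because that product forms the stabilised diketonate that drives the equilibrium, and the α-branched ester does not self-condense.

Step 2
Reactants: 3 2,9-dimethyldec-8-ene-3,5-dione; 4 diethyl oxalate
Product: 6 3-(2-methylpropanoyl)-5-(3-methylbut-2-en-1-yl)cyclopentane-1,2,4-trione (enolised), via oxalyl keto ester 5 (not isolated)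
Conditions: NaOEt (3 equiv), EtOH, 0 °C then reflux; aq. HCl
Reagents that add atoms: none
Why: Double Claisen condensation (oxalylation of the central carbon, then Dieckmann closure by the methylene next to C9), the classical entry to 3-acylcyclopentane-1,2,4-triones; closure through the methylene gives the doubly enolisable product and is favoured over closure through the hindered isopropyl methine.

Step 3
Reactants: 6 3-(2-methylpropanoyl)-5-(3-methylbut-2-en-1-yl)cyclopentane-1,2,4-trione; 7 3-methylbut-2-en-1-ol
Product: 8 2-[(3-methylbut-2-en-1-yl)oxy]-3-(2-methylpropanoyl)-5-(3-methylbut-2-en-1-yl)cyclopent-2-ene-1,4-dione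
Conditions: PPh3 (1.05 equiv), DIAD (1.05 equiv), 7 (1.0 equiv), THF, 0 °C to rt
Reagents that add atoms: none
Why: Mitsunobu O-alkylation of a strongly acidic enol, which avoids alkylation at the triacyl carbon; the oxygen on C2 should react because C2, as part of the α-dione, is the best acceptor and carries most of the enolate charge, and it is the least hindered of the three oxygens.

Step 4
Reactants: 8 2-[(3-methylbut-2-en-1-yl)oxy]-3-(2-methylpropanoyl)-5-(3-methylbut-2-en-1-yl)cyclopent-2-ene-1,4-dione
Product: 9 (3R)-3-(2-methylbut-3-en-2-yl)-3-(2-methylpropanoyl)-5-(3-methylbut-2-en-1-yl)cyclopentane-1,2,4-trione (ring position 3 is C1)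
Conditions: Cu(OTf)2 (10 mol %), (S,S)-2,2'-(propane-2,2-diyl)bis(4-tert-butyl-4,5-dihydrooxazole) (11 mol %), 4 Å molecular sieves, CH2Cl2, −20 °C to rt
Reagents that add atoms: none
Why: Proposed new method: divalent copper is expected to bind the ether oxygen on C2 and the C3 carbonyl oxygen of 8 in a five-membered chelate, polarising the O–CH2 bond and accelerating a chair-like [3,3] shift that forms C1–C8 with allyl inversion, while the tert-butyl groups of the ligand block one face of the flat enol ether so that the dimethylallyl terminus reaches the Si face of C1 (priorities C9 > acyl carbon > C2) and C1 becomes (R); the closest known reaction type is the Cu(OTf)2–bis(oxazoline)-catalysed enantioselective Claisen rearrangement of 2-alkoxycarbonyl allyl vinyl ethers, which has not been shown for cyclic triketone enol ethers or for prenyl ethers that form two adjacent quaternary carbons.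

Step 5
Reactants: 9 (3R)-3-(2-methylbut-3-en-2-yl)-3-(2-methylpropanoyl)-5-(3-methylbut-2-en-1-yl)cyclopentane-1,2,4-trione
Product: 10 (3S)-5-iodo-3-(2-methylbut-3-en-2-yl)-3-(2-methylpropanoyl)-5-(3-methylbut-2-en-1-yl)cyclopentane-1,2,4-trione (both C5 epimers)
Conditions: NIS (1.05 equiv), Et3N (10 mol %), CH2Cl2, −40 °C, dark; used without storage
Reagents that add atoms: N-iodosuccinimide, O=C1CCC(=O)N1I
Why: Electrophilic α-iodination of an enolised 1,3-dione at C5, its only enolisable carbon; the enol carbon is far more nucleophilic than the prenyl alkenes at low temperature, the C5 configuration is irrelevant, and the descriptor at C1 changes only because iodine alters the priorities.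

Step 6
Reactants: 10 (3S)-5-iodo-3-(2-methylbut-3-en-2-yl)-3-(2-methylpropanoyl)-5-(3-methylbut-2-en-1-yl)cyclopentane-1,2,4-trione
Product: 11 (1R,5R,7R)-7-iodo-8,8-dimethyl-1-(2-methylpropanoyl)-5-(3-methylbut-2-en-1-yl)bicyclo[3.2.1]octane-2,3,9-trione (iodide equatorial)
Conditions: Et3B (0.3 equiv), air (trace), PhH (0.02 M), 25 °C
Reagents that add atoms: none
Why: Ethyl radicals from Et3B and oxygen abstract iodine from the weak tertiary C5–I bond, giving a planar, electrophilic radical delocalised over the C9 and C3 carbonyls, so both C5 epimers of 10 converge. This radical adds to the unsubstituted terminus C6 of the vinyl group on C8 in a 6-endo-trig closure through a chair-like transition state, forming C5–C6 and the ring C5–C6–C7–C8–C1–C9. The closest known reaction type is the iodine-atom-transfer cyclisation of α-iodo-1,3-dicarbonyl compounds, together with Mn(OAc)3-type oxidative cyclisations, in which radicals with a carbonyl inside the forming ring close 6-endo onto terminal alkenes. The 5-exo mode is disfavoured because it would attack the neopentyl carbon C7 and give a strained bicyclo[2.2.1] skeleton. C5 is controlled by the tether: the vinyl group is joined to C5 through C1 and the one-atom bridge C9, so the new bond can form only on the ring face that carries C8, which fixes C5 relative to the Claisen-set C1. The secondary C7 radical takes iodine from another molecule of 10 on its open equatorial side, giving the equatorial iodide and carrying the chain; this centre is reset in step 7. The step needs 6-endo regioselectivity and radical rather than ionic iodine transfer; the first is secured by the carbonyl in the ring and the hindered C7, the second by neutral, cold, dilute conditions without hydrogen donors or Lewis acids.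

Step 7
Reactants: 11 (1R,5R,7R)-7-iodo-8,8-dimethyl-1-(2-methylpropanoyl)-5-(3-methylbut-2-en-1-yl)bicyclo[3.2.1]octane-2,3,9-trione; 12 allyltributylstannane
Product: 13 (1R,5R,7R)-8,8-dimethyl-1-(2-methylpropanoyl)-5-(3-methylbut-2-en-1-yl)-7-(prop-2-en-1-yl)bicyclo[3.2.1]octane-2,3,9-trione
Conditions: 12 (3 equiv), AIBN (0.2 equiv), PhH, 80 °C
Reagents that add atoms: none
Why: Keck radical allylation; the planar C7 radical is attacked by the stannane on its equatorial side, away from the C2–C3 bridge that blocks the axial side, so the allyl group ends equatorial (7R).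

Step 8
Reactants: 13 (1R,5R,7R)-8,8-dimethyl-1-(2-methylpropanoyl)-5-(3-methylbut-2-en-1-yl)-7-(prop-2-en-1-yl)bicyclo[3.2.1]octane-2,3,9-trione; 14 2-methylbut-2-ene
Product: 15 (1R,5R,7R)-8,8-dimethyl-1-(2-methylpropanoyl)-5,7-bis(3-methylbut-2-en-1-yl)bicyclo[3.2.1]octane-2,3,9-trione
Conditions: second-generation Grubbs catalyst (5 mol %), 14 (40 equiv), CH2Cl2, 40 °C
Reagents that add atoms: none
Why: Olefin cross-metathesis converts the terminal allyl group into a prenyl group with loss of propene; the existing trisubstituted prenyl group can only exchange degenerately.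

Step 9
Reactants: 15 (1R,5R,7R)-8,8-dimethyl-1-(2-methylpropanoyl)-5,7-bis(3-methylbut-2-en-1-yl)bicyclo[3.2.1]octane-2,3,9-trione; 16 2-methylfuran
Product: 18 (1R,3S,5S,7R)-3-hydroxy-8,8-dimethyl-3-(5-methylfuran-2-yl)-1-(2-methylpropanoyl)-5,7-bis(3-methylbut-2-en-1-yl)bicyclo[3.2.1]octane-2,9-dione (hydroxyl endo), via 5-methyl-2-furyllithium 17 (not isolated)
Conditions: 16 (1.2 equiv), n-BuLi (1.15 equiv), THF, 0 °C; then 15, THF, −78 °C; sat. aq. NH4Cl at −78 °C
Reagents that add atoms: none
Why: 1,2-Addition of a small heteroaryllithium to the vicinal dione, the most electrophilic carbonyl pair; C3 is preferred over C2, which is flanked by the isobutyryl group and C8, and attack comes from the exo face (C9 side) because the endo face lies under the six-membered ring, so the hydroxyl ends endo and C3 is (S).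

Step 10
Reactants: 18 (1R,3S,5S,7R)-3-hydroxy-8,8-dimethyl-3-(5-methylfuran-2-yl)-1-(2-methylpropanoyl)-5,7-bis(3-methylbut-2-en-1-yl)bicyclo[3.2.1]octane-2,9-dione
Product: 21 spiro hemiketal of the Z-enedione: C3 oxygen closed onto the methyl ketone as a 6-hydroxy-6-methyl-2H-pyran-3(6H)-one ring spiro-fused at C3 (both anomers), via furan endoperoxide 19 (not isolated), via open Z-enedione 20 (not isolated)
Conditions: O2, visible light, tetraphenylporphyrin (1 mol %), CH2Cl2, −78 °C; then Me2S (3 equiv), −78 °C to rt
Reagents that add atoms: dioxygen, O=O
Why: Singlet-oxygen [4+2] addition to the 2,5-disubstituted furan, which is expected to be much faster than the ene reaction of the trisubstituted prenyl alkenes, then sulfide reduction of the endoperoxide to the Z-enedione, which closes onto the C3 hydroxyl (Achmatowicz-type outcome); the Z geometry comes from the furan ring and no existing stereocentre is touched.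

Step 11
Reactants: 21 spiro hemiketal of the Z-enedione
Product: 22 (1R,3S,5S,7R)-3-hydroxy-3-[(2Z)-4-hydroxy-4-methylpent-2-enoyl]-8,8-dimethyl-1-(2-methylpropanoyl)-5,7-bis(3-methylbut-2-en-1-yl)bicyclo[3.2.1]octane-2,9-dione (target)
Conditions: MeMgBr (3.5 equiv), CeCl3 (3.5 equiv, dried), THF, −78 °C; sat. aq. NH4Cl at −78 °C
Reagents that add atoms: methylmagnesium bromide, C[Mg]Br
Why: The first equivalent deprotonates the hemiketal, which opens to the Z-enedione alkoxide; the weakly basic organocerium methyl then adds 1,2 to the methyl ketone, the only carbonyl not flanked by a quaternary carbon; no stereocentre is formed and the Z double bond is untouched.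

## Compound list

1 | 6-methylhept-5-en-2-one | CC(=O)CCC=C(C)C | starting material
2 | ethyl 2-methylpropanoate | CCOC(=O)C(C)C | starting material
3 | 2,9-dimethyldec-8-ene-3,5-dione | CC(C)C(=O)CC(=O)CCC=C(C)C | intermediate
4 | diethyl oxalate | CCOC(=O)C(=O)OCC | starting material
5 | ethyl 8-methyl-3-(2-methylpropanoyl)-2,4-dioxonon-7-enoate | CCOC(=O)C(=O)C(C(=O)C(C)C)C(=O)CCC=C(C)C | intermediate
6 | 3-(2-methylpropanoyl)-5-(3-methylbut-2-en-1-yl)cyclopentane-1,2,4-trione (enolised) | CC(C)C(=O)C1C(=O)C(=O)C(CC=C(C)C)C1=O | intermediate
7 | 3-methylbut-2-en-1-ol | CC(C)=CCO | starting material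
8 | 2-[(3-methylbut-2-en-1-yl)oxy]-3-(2-methylpropanoyl)-5-(3-methylbut-2-en-1-yl)cyclopent-2-ene-1,4-dione | CC(C)C(=O)C1=C(OCC=C(C)C)C(=O)C(CC=C(C)C)C1=O | intermediate
9 | (3R)-3-(2-methylbut-3-en-2-yl)-3-(2-methylpropanoyl)-5-(3-methylbut-2-en-1-yl)cyclopentane-1,2,4-trione | C=CC(C)(C)[C@]1(C(=O)C(C)C)C(=O)C(=O)C(CC=C(C)C)C1=O | intermediate
10 | (3S)-5-iodo-3-(2-methylbut-3-en-2-yl)-3-(2-methylpropanoyl)-5-(3-methylbut-2-en-1-yl)cyclopentane-1,2,4-trione | C=CC(C)(C)[C@]1(C(=O)C(C)C)C(=O)C(=O)C(I)(CC=C(C)C)C1=O | intermediate
11 | (1R,5R,7R)-7-iodo-8,8-dimethyl-1-(2-methylpropanoyl)-5-(3-methylbut-2-en-1-yl)bicyclo[3.2.1]octane-2,3,9-trione | I[C@@H]1C[C@]2(CC=C(C)C)C(=O)[C@@](C(=O)C(C)C)(C(=O)C2=O)C1(C)C | intermediate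
12 | allyltributylstannane | C=CC[Sn](CCCC)(CCCC)CCCC | starting material
13 | (1R,5R,7R)-8,8-dimethyl-1-(2-methylpropanoyl)-5-(3-methylbut-2-en-1-yl)-7-(prop-2-en-1-yl)bicyclo[3.2.1]octane-2,3,9-trione | C=CC[C@@H]1C[C@]2(CC=C(C)C)C(=O)[C@@](C(=O)C(C)C)(C(=O)C2=O)C1(C)C | intermediate
14 | 2-methylbut-2-ene | CC=C(C)C | starting material
15 | (1R,5R,7R)-8,8-dimethyl-1-(2-methylpropanoyl)-5,7-bis(3-methylbut-2-en-1-yl)bicyclo[3.2.1]octane-2,3,9-trione | CC(C)=CC[C@@H]1C[C@]2(CC=C(C)C)C(=O)[C@@](C(=O)C(C)C)(C(=O)C2=O)C1(C)C | intermediate
16 | 2-methylfuran | Cc1ccco1 | starting material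
17 | 5-methyl-2-furyllithium | Cc1ccc([Li])o1 | intermediate
18 | (1R,3S,5S,7R)-3-hydroxy-8,8-dimethyl-3-(5-methylfuran-2-yl)-1-(2-methylpropanoyl)-5,7-bis(3-methylbut-2-en-1-yl)bicyclo[3.2.1]octane-2,9-dione | CC(C)=CC[C@@H]1C[C@]2(CC=C(C)C)C(=O)[C@@](C(=O)C(C)C)(C(=O)[C@@]2(O)c3ccc(C)o3)C1(C)C | intermediate
19 | endoperoxide of 18 (4-methyl-2,3,7-trioxabicyclo[2.2.1]hept-5-en-1-yl group on C3) | CC(C)=CC[C@@H]1C[C@]2(CC=C(C)C)C(=O)[C@@](C(=O)C(C)C)(C(=O)[C@@]2(O)C3(C=CC4(C)O3)OO4)C1(C)C | intermediate
20 | (1R,3S,5S,7R)-3-hydroxy-8,8-dimethyl-1-(2-methylpropanoyl)-5,7-bis(3-methylbut-2-en-1-yl)-3-[(2Z)-4-oxopent-2-enoyl]bicyclo[3.2.1]octane-2,9-dione | CC(C)=CC[C@@H]1C[C@]2(CC=C(C)C)C(=O)[C@@](C(=O)C(C)C)(C(=O)[C@@]2(O)C(=O)/C=C\C(C)=O)C1(C)C | intermediate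
21 | spiro hemiketal of 20 (6-hydroxy-6-methyl-2H-pyran-3(6H)-one ring spiro at C3, both anomers) | CC(C)=CC[C@@H]1C[C@]2(CC=C(C)C)C(=O)[C@@](C(=O)C(C)C)(C(=O)[C@@]2(OC3(C)O)C(=O)C=C3)C1(C)C | intermediate
22 | (1R,3S,5S,7R)-3-hydroxy-3-[(2Z)-4-hydroxy-4-methylpent-2-enoyl]-8,8-dimethyl-1-(2-methylpropanoyl)-5,7-bis(3-methylbut-2-en-1-yl)bicyclo[3.2.1]octane-2,9-dione | CC(C)=CC[C@@H]1C[C@]2(CC=C(C)C)C(=O)[C@@](C(=O)C(C)C)(C(=O)[C@@]2(O)C(=O)/C=C\C(C)(C)O)C1(C)C | target

Total step count: 11. Longest linear sequence: 11 steps (1 to 22).

## Least certain steps

**Step 4 (Proposed new method).**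
- **Risk.** Loss of enantiofacial control, or a stepwise ion-pair pathway in place of the concerted shift. The prenyl cation and the triketonate are both well stabilised, so Lewis-acid ionisation could lead to a formal [1,3] shift, return to oxygen or racemisation. The labile C5 centre, and any ether regioisomers from step 3 (oxygen on C9 or on the acyl group), would offer the catalyst other binding modes.
- **Fallback (known chemistry).** It sets out from 8 and comes back at 9. Compound 8 is heated in toluene at 110 °C for an uncatalysed Claisen rearrangement, in which every O-prenyl regioisomer converges on the same constitution. This gives racemic 3-(2-methylbut-3-en-2-yl)-3-(2-methylpropanoyl)-5-(3-methylbut-2-en-1-yl)cyclopentane-1,2,4-trione F1. The enantiomers are then separated by preparative chromatography on a polysaccharide-carbamate chiral stationary phase to give 9.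

**Step 6 (key step).**
- **Risk.** Ionic transfer of the electrophilic iodine of 10 to a prenyl double bond, chain failure with simple reduction at C5, or loss of HI from 11. The tertiary α-iodo-1,3-dione is an iodonium donor as well as a radical precursor, and its C–I bond is weak.
- **Fallback.** It sets out from 9 and comes back at 13.
  - The enolate of 9 is sulfenylated with bis(ethoxythiocarbonyl) disulfide to give the C5 O-ethyl xanthate of the trione, F2.
  - Heating with a sub-stoichiometric amount of dilauroyl peroxide in 1,2-dichloroethane effects a xanthate-group-transfer 6-endo cyclisation to the bicyclic C7 O-ethyl xanthate F3.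
  - Radical allylation of F3 with allyl ethyl sulfone and dilauroyl peroxide gives 13.

**Step 9.**
- **Risk.** Attack at C2 or from the endo face, or fragmentation of the lithium alkoxide by retro-aldol cleavage of C3–C5 or by acyl shift. C2 is electronically the more activated carbonyl even though it is the more shielded, and the alkoxide is both an aldolate and an α-ketol.
- **Fallback.** It sets out from 15 and comes back at 18. Compound 15 is treated with 16 and Sc(OTf)3 (10 mol %) in CH2Cl2 at 0 °C in a Friedel–Crafts hydroxyalkylation. This avoids any metal alkoxide and, being reversible under acid, should favour the less congested C3 exo adduct; no new compound is made (F0).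

**Step 11.**
- **Risk.** Addition to the enone carbonyl next to C3, conjugate addition to the enedione, incomplete opening of the hemiketal, or base-induced cleavage of the bis-alkoxide. Five carbonyls compete, and the product alkoxide is an aldolate.
- **Fallback.** It sets out from 15 and comes back at 22, bypassing 18 and 21.
  - Lithiated methoxyallene (methoxyallene, n-BuLi, THF, −78 °C) is added to C3 of 15 from the exo face to give the 3-hydroxy-3-(1-methoxypropa-1,2-dien-1-yl) adduct F4.
  - Mild aqueous acid hydrolyses the allenyl ether to the 3-hydroxy-3-(prop-2-enoyl) compound F5.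
  - Cross-metathesis of F5 with 2-methylbut-3-en-2-ol (second-generation Hoveyda–Grubbs catalyst, CH2Cl2, 40 °C) gives the (E)-isomer of the target, F6.
  - Sensitised irradiation isomerises F6 to the Z-enone 22, which is drawn off from the photoequilibrium by reversible hemiketal closure of the Z-isomer.

## Further compounds

F1 | step 4 | racemic 3-(2-methylbut-3-en-2-yl)-3-(2-methylpropanoyl)-5-(3-methylbut-2-en-1-yl)cyclopentane-1,2,4-trione | C=CC(C)(C)C1(C(=O)C(C)C)C(=O)C(=O)C(CC=C(C)C)C1=O
F2 | step 6 | O-ethyl S-[(3S)-3-(2-methylbut-3-en-2-yl)-3-(2-methylpropanoyl)-1-(3-methylbut-2-en-1-yl)-2,4,5-trioxocyclopentyl] dithiocarbonate (C5 xanthate) | C=CC(C)(C)[C@]1(C(=O)C(C)C)C(=O)C(=O)C(SC(=S)OCC)(CC=C(C)C)C1=O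
F3 | step 6 | bicyclic C7 O-ethyl xanthate (analogue of 11 with SC(=S)OEt in place of iodine, equatorial) | CCOC(=S)S[C@@H]1C[C@]2(CC=C(C)C)C(=O)[C@@](C(=O)C(C)C)(C(=O)C2=O)C1(C)C
F0 | step 9 | none | none
F4 | step 11 | (1R,3S,5S,7R)-3-hydroxy-3-(1-methoxypropa-1,2-dien-1-yl)-8,8-dimethyl-1-(2-methylpropanoyl)-5,7-bis(3-methylbut-2-en-1-yl)bicyclo[3.2.1]octane-2,9-dione | CC(C)=CC[C@@H]1C[C@]2(CC=C(C)C)C(=O)[C@@](C(=O)C(C)C)(C(=O)[C@@]2(O)C(OC)=C=C)C1(C)C
F5 | step 11 | (1R,3S,5S,7R)-3-hydroxy-8,8-dimethyl-1-(2-methylpropanoyl)-5,7-bis(3-methylbut-2-en-1-yl)-3-(prop-2-enoyl)bicyclo[3.2.1]octane-2,9-dione | CC(C)=CC[C@@H]1C[C@]2(CC=C(C)C)C(=O)[C@@](C(=O)C(C)C)(C(=O)[C@@]2(O)C(=O)C=C)C1(C)C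
F6 | step 11 | (E)-isomer of 22 | CC(C)=CC[C@@H]1C[C@]2(CC=C(C)C)C(=O)[C@@](C(=O)C(C)C)(C(=O)[C@@]2(O)C(=O)/C=C/C(C)(C)O)C1(C)C
A1 | alternative 1 | 6,6-dimethyl-5-(2-methylpropanoyl)-1,7-bis(3-methylbut-2-en-1-yl)bicyclo[3.3.1]nonane-2,3,4,9-tetraone (bridged tetraone) | CC(C)=CC[C@@H]1C[C@]2(CC=C(C)C)C(=O)[C@@](C(=O)C(C)C)(C(=O)C(=O)C2=O)C1(C)C
A2 | alternative 1 | lithium acetylide of triethyl[(2-methylbut-3-yn-2-yl)oxy]silane | [Li]C#CC(C)(C)O[Si](CC)(CC)CC
A3 | alternative 1 | ring-contracted ynone carbinol (22 with an alkyne in place of the Z-alkene and a triethylsilyl ether) | CC(C)=CC[C@@H]1C[C@]2(CC=C(C)C)C(=O)[C@@](C(=O)C(C)C)(C(=O)[C@@]2(O)C(=O)C#CC(C)(C)O[Si](CC)(CC)CC)C1(C)C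
A4 | alternative 2 | 2-(bromomethyl)-3-methylbut-2-enal | O=CC(CBr)=C(C)C
A5 | alternative 2 | bicyclic 2,3,9-trione with an equatorial C7 aldehyde | O=C[C@@H]1C[C@]2(CC=C(C)C)C(=O)[C@@](C(=O)C(C)C)(C(=O)C2=O)C1(C)C
A6 | alternative 3 | 3-diazo-6,6-dimethyl-5-(2-methylpropanoyl)-1,7-bis(3-methylbut-2-en-1-yl)bicyclo[3.3.1]nonane-2,4,9-trione | CC(C)=CC[C@@H]1C[C@]2(CC=C(C)C)C(=O)[C@@](C(=O)C(C)C)(C(=O)C(=[N+]=[N-])C2=O)C1(C)C
A7 | alternative 3 | ring-contracted bicyclo[3.2.1] β-keto methyl ester (ester on C3, exo) | CC(C)=CC[C@@H]1C[C@]2(CC=C(C)C)C(=O)[C@@](C(=O)C(C)C)(C(=O)[C@H]2C(=O)OC)C1(C)C
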